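## Retrosynthetic overview

1. Target ⇐ 9‑O‑TBS macrocyclic 14,18‑diol (acetylation, then desilylation) ⇐ macrocyclic ethyl ester (C18 at the ester level).
2. The only ring, the 14‑membered carbocycle, is closed late by an intramolecular Horner–Wadsworth–Emmons olefination that forms C12=C13 as the (E)‑enoate.
3. The open chain comes from C11–C12 alkylation of triethyl phosphonoacetate and a C6–C7 Negishi alkenyl–allyl coupling between a northern allylic chloride (C1–C6, C13, C14) and a southern (Z)‑vinyl iodide (C7–C11).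
4. Northern half ⇐ geraniol: allylic oxidation, allylic borylation, then a chiral‑phosphoric‑acid‑catalysed anti‑allylboration of TBSOCH2CHO that sets C1 and C14.
5. Southern half ⇐ propargyl alcohol: anti‑carbomagnesiation/iodination, oxidation, vinyl addition, then a lipase‑catalysed kinetic resolution that sets C9.

Convention: locants C1–C14 and C18 follow the target ring (C1 = CH bearing isopropenyl, then C2, C3, C4(Me)=C5, C6, C7=C8(Me), C9(O), C10, C11, C12(C18)=C13, C14(O)).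

Assumption: (R)‑TRIP delivers the allyl group to the Re face of the aldehyde (its usual sense); if the opposite sense is found, (S)‑TRIP is used.

## Route

Step 1
Reactants: 1 geraniol
Product: 2 geranyl 4‑methoxybenzyl (PMB) ether
Conditions: NaH, PMBCl, Bu4NI (cat.), THF/DMF, 0 °C → rt
Reagents that add atoms: 4‑methoxybenzyl chloride, COc1ccc(CCl)cc1
Why: Williamson etherification gives an allylic ether that survives SeO2, Pd(0), Brønsted‑acid catalysis and fluoride and is later removed oxidatively.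

Step 2
Reactants: 2 geranyl PMB ether
Product: 3 (2E,6E)‑8‑(4‑methoxybenzyloxy)‑2,6‑dimethylocta‑2,6‑dien‑1‑ol
Conditions: SeO2 (cat.), t‑BuOOH, salicylic acid (cat.), CH2Cl2, rt
Reagents that add atoms: tert‑butyl hydroperoxide, CC(C)(C)OO (terminal oxidant; O delivered through catalytic SeO2, O=[Se]=O)
Why: Sharpless‑type SeO2 allylic oxidation (ene/[2,3] shift) hydroxylates the (E)‑methyl of the more electron‑rich terminal trisubstituted alkene, giving the E allylic alcohol.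

Step 3
Reactants: 3 allylic alcohol
Product: 4 (2E,6E)‑8‑(4‑methoxybenzyloxy)‑2,6‑dimethylocta‑2,6‑dien‑1‑yl acetate
Conditions: Ac2O, pyridine, DMAP (cat.), CH2Cl2, 0 °C
Reagents that add atoms: acetic anhydride, CC(=O)OC(C)=O
Why: Simple acylation installs the leaving group for π‑allyl palladium formation.

Step 4
Reactants: 4 allylic acetate
Product: 5 pinacol (2E,6E)‑8‑(4‑methoxybenzyloxy)‑2,6‑dimethylocta‑2,6‑dien‑1‑ylboronate
Conditions: B2pin2, Pd2(dba)3 (2.5 mol %), DMSO, 50 °C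
Reagents that add atoms: bis(pinacolato)diboron, CC1(C)OB(OC1(C)C)B1OC(C)(C)C(C)(C)O1
Why: Miyaura‑type allylic borylation (π‑allyl‑Pd/diboron transmetalation) gives the linear (E)‑allylboronate, and the allylic PMB ether is not ionised.

Step 5
Reactants: 5 allylboronate; 6 (tert‑butyldimethylsilyloxy)acetaldehyde
Product: 8 (2R,3R,6E)‑1‑(tert‑butyldimethylsilyloxy)‑8‑(4‑methoxybenzyloxy)‑6‑methyl‑3‑(prop‑1‑en‑2‑yl)oct‑6‑en‑2‑ol, via pinacol borate ester 7 (not isolated)
Conditions: (R)‑TRIP (5 mol %), 4 Å MS, toluene, −30 °C; aq. NaHCO3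
Reagents that add atoms: none
Why: Chiral‑phosphoric‑acid‑catalysed allylboration through a closed chair transition state: the (E)‑γ‑substituent gives the anti adduct (C1 relative to C14) and the catalyst, hydrogen‑bonded to the boronate oxygen and formyl H, selects the aldehyde Re face (C14), so both stereocentres are set here by asymmetric catalysis.

Step 6
Reactants: 8 silyl ether alcohol
Product: 9 (2R,3R,6E)‑8‑(4‑methoxybenzyloxy)‑6‑methyl‑3‑(prop‑1‑en‑2‑yl)oct‑6‑ene‑1,2‑diol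
Conditions: TBAF, THF, 0 °C → rt
Reagents that add atoms: none
Why: Fluoride desilylation frees the primary alcohol so both hydroxyls can carry the same, more labile silyl group.

Step 7
Reactants: 9 diol
Product: 10 (2R,3R,6E)‑8‑(4‑methoxybenzyloxy)‑6‑methyl‑3‑(prop‑1‑en‑2‑yl)‑1,2‑bis(triethylsilyloxy)oct‑6‑ene
Conditions: TESOTf, 2,6‑lutidine, CH2Cl2, −78 → 0 °C
Reagents that add atoms: triethylsilyl triflate, CC[Si](CC)(CC)OS(=O)(=O)C(F)(F)F
Why: Bis‑silylation gives a primary TES ether that can later be oxidised directly and a secondary TES ether that can later be removed beside a TBS ether.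

Step 8
Reactants: 10 bis‑TES PMB ether
Product: 11 (2E,6R,7R)‑3‑methyl‑6‑(prop‑1‑en‑2‑yl)‑7,8‑bis(triethylsilyloxy)oct‑2‑en‑1‑ol
Conditions: DDQ, CH2Cl2/pH 7 buffer, 0 °C
Reagents that add atoms: none
Why: Oxidative PMB cleavage (single‑electron oxidation of the electron‑rich benzyl ether) under buffered conditions leaves TES ethers and the alkenes untouched.

Step 9
Reactants: 11 allylic alcohol
Product: 12 (2E,6R,7R)‑1‑chloro‑3‑methyl‑6‑(prop‑1‑en‑2‑yl)‑7,8‑bis(triethylsilyloxy)oct‑2‑ene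
Conditions: NCS, Me2S, CH2Cl2, −20 → 0 °C
Reagents that add atoms: N‑chlorosuccinimide, O=C1CCC(=O)N1Cl
Why: Corey–Kim chlorination displaces the allylic alkoxysulfonium by chloride in an SN2 sense under neutral conditions, without allylic transposition or E/Z loss.

Step 10
Reactants: 13 propargyl alcohol
Product: 15 (Z)‑3‑iodo‑2‑methylprop‑2‑en‑1‑ol, via (Z)‑alkenylmagnesium alkoxide 14 (not isolated)
Conditions: MeMgBr (3 equiv), CuI (20 mol %), THF, −20 °C → rt; then I2, −78 → 0 °C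
Reagents that add atoms: methylmagnesium bromide, C[Mg]Br; iodine, II
Why: Copper‑catalysed anti‑carbomagnesiation of the propargylic alkoxide is chelate‑directed, placing Mg cis to CH2O, and iodinolysis with retention gives the (Z)‑vinyl iodide.

Step 11
Reactants: 15 (Z)‑iodo allylic alcohol
Product: 16 (Z)‑3‑iodo‑2‑methylprop‑2‑enal
Conditions: activated MnO2, CH2Cl2, rt, dark; used crude
Reagents that add atoms: none
Why: Neutral MnO2 allylic oxidation gives the enal without Z→E isomerisation.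

Step 12
Reactants: 16 (Z)‑iodo enal
Product: 17 rac‑(1Z)‑1‑iodo‑2‑methylpenta‑1,4‑dien‑3‑ol
Conditions: CH2=CHMgBr, THF, −78 °C; aq. NH4Cl
Reagents that add atoms: vinylmagnesium bromide, C=C[Mg]Br
Why: Grignard 1,2‑addition at −78 °C (no I/Mg exchange) builds C9–C11 and the racemic C9 carbinol.

Step 13
Reactants: 17 racemic dienol
Product: 18 (1Z,3S)‑1‑iodo‑2‑methylpenta‑1,4‑dien‑3‑ol
Conditions: lipase (Candida antarctica lipase B, immobilised), vinyl acetate, MTBE, 30 °C, to about 55 % conversion; chromatography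
Reagents that add atoms: none
Why: Lipase (serine hydrolase) kinetic resolution by irreversible transesterification: following the Kazlauskas rule (vinyl = medium, iodo‑methylvinyl = large) the (R)‑alcohol is acetylated and the (S)‑alcohol, the C9 configuration of the target, is recovered in high ee.

Step 14
Reactants: 18 (S)‑dienol
Product: 19 tert‑butyl{[(1Z,3S)‑1‑iodo‑2‑methylpenta‑1,4‑dien‑3‑yl]oxy}dimethylsilane
Conditions: TBSCl, imidazole, DMF, rt
Reagents that add atoms: tert‑butyldimethylsilyl chloride, CC(C)(C)[Si](C)(C)Cl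
Why: Silylation gives the C9 protecting group that lasts to the final step.

Step 15
Reactants: 19 TBS ether
Product: 21 (3S,4Z)‑3‑(tert‑butyldimethylsilyloxy)‑5‑iodo‑4‑methylpent‑4‑en‑1‑ol, via B‑alkyl‑9‑BBN adduct 20 (not isolated)
Conditions: 9‑BBN, THF, 0 °C → rt; then NaOH, H2O2, 0 °C
Reagents that add atoms: hydrogen peroxide, OO
Why: Hydroboration–oxidation with 9‑BBN is anti‑Markovnikov and attacks only the monosubstituted vinyl group, not the trisubstituted vinyl iodide.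

Step 16
Reactants: 21 primary alcohol
Product: 22 (1Z,3S)‑3‑(tert‑butyldimethylsilyloxy)‑5‑chloro‑1‑iodo‑2‑methylpent‑1‑ene
Conditions: PPh3, NCS, THF, 0 °C → rt
Reagents that add atoms: N‑chlorosuccinimide, O=C1CCC(=O)N1Cl
Why: Appel‑type chlorination gives a primary chloride that is inert to t‑BuLi at −78 °C and to Pd(0), yet can be activated later.

Step 17
Reactants: 22 (Z)‑vinyl iodide; 12 allylic chloride
Product: 25 (3S,4Z,7E,11R,12R)‑3‑(tert‑butyldimethylsilyloxy)‑1‑chloro‑4,8‑dimethyl‑11‑(prop‑1‑en‑2‑yl)‑12,13‑bis(triethylsilyloxy)trideca‑4,7‑diene, via (Z)‑alkenyllithium 23 (not isolated), via (Z)‑alkenylzinc bromide 24 (not isolated)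
Conditions: 22, t‑BuLi (2.1 equiv), Et2O, −78 °C; ZnBr2, THF, −78 → 0 °C; then 12, Pd(PPh3)4 (5 mol %), THF, rt
Reagents that add atoms: none
Why: Li–I exchange and Zn transmetalation proceed with retention, and the Negishi alkenyl–allyl coupling attacks the π‑allyl at its primary terminus, forming C6–C7 with both alkene geometries kept.

Step 18
Reactants: 25 alkyl chloride
Product: 26 the corresponding 1‑iodo compound (C11–I)
Conditions: NaI, 2‑butanone, 70 °C
Reagents that add atoms: sodium iodide, [Na+].[I-]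
Why: Finkelstein exchange activates C11 for C‑alkylation, and the silyl ethers and alkenes are inert.

Step 19
Reactants: 26 alkyl iodide; 27 triethyl phosphonoacetate
Product: 28 ethyl (5S,6Z,9E,13R,14R)‑5‑(tert‑butyldimethylsilyloxy)‑2‑(diethoxyphosphoryl)‑6,10‑dimethyl‑13‑(prop‑1‑en‑2‑yl)‑14,15‑bis(triethylsilyloxy)pentadeca‑6,9‑dienoate (C2 epimers)
Conditions: 27 (3 equiv), NaH, DMF, 0 °C; then 26, 50 °C
Reagents that add atoms: none
Why: SN2 C‑alkylation of the stabilised phosphonoacetate anion installs C12 and C18 together with the olefination handle; the new centre is lost in the olefination.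

Step 20
Reactants: 28 phosphonate bis‑TES ether
Product: 30 ethyl (5S,6Z,9E,13R,14R)‑5‑(tert‑butyldimethylsilyloxy)‑2‑(diethoxyphosphoryl)‑6,10‑dimethyl‑15‑oxo‑13‑(prop‑1‑en‑2‑yl)‑14‑(triethylsilyloxy)pentadeca‑6,9‑dienoate, via alkoxydimethylsulfonium chloride 29 (not isolated)
Conditions: (COCl)2, DMSO, CH2Cl2, −78 → −35 °C; then Et3N, −78 → 0 °C; used crude
Reagents that add atoms: none
Why: Under Swern conditions activated DMSO cleaves only the primary TES ether and oxidises it in situ to the α‑silyloxy aldehyde, leaving the secondary silyl ethers and C14 untouched.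

Step 21
Reactants: 30 aldehyde phosphonate
Product: 31 macrocyclic ethyl ester (1R,9S,14S; 4E,7Z,12E): C12–CO2Et, 9‑OTBS, 14‑OTES
Conditions: LiCl, DBU, MeCN, rt, syringe‑pump addition to 1 mM
Reagents that add atoms: none
Why: Intramolecular Horner–Wadsworth–Emmons olefination under Masamune–Roush conditions closes the 14‑membered ring as the thermodynamic (E)‑enoate (ester trans to C14) without epimerising C14; the C14 label changes R→S only because C13 drops in CIP priority.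

Step 22
Reactants: 31 macrocyclic enoate
Product: 32 macrocyclic C18 allylic alcohol (C12–CH2OH, 9‑OTBS, 14‑OTES)
Conditions: DIBAL‑H, CH2Cl2, −78 °C; Rochelle salt
Reagents that add atoms: none
Why: DIBAL 1,2‑reduction of the enoate gives the allylic alcohol and keeps the double‑bond geometry.

Step 23
Reactants: 32 TES/TBS ether
Product: 33 macrocyclic 14,18‑diol 9‑TBS ether
Conditions: PPTS (cat.), MeOH/CH2Cl2, 0 °C
Reagents that add atoms: none
Why: Acid‑catalysed methanolysis removes the TES ether about two orders of magnitude faster than the secondary TBS ether.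

Step 24
Reactants: 33 diol
Product: 34 14,18‑diacetate 9‑TBS ether
Conditions: Ac2O, pyridine, DMAP (cat.), CH2Cl2, rt
Reagents that add atoms: acetic anhydride, CC(=O)OC(C)=O
Why: DMAP‑catalysed acylation esterifies both free hydroxyls while C9 stays masked.

Step 25
Reactants: 34 diacetate TBS ether
Product: 35 CNP0097266.2 (target)
Conditions: HF·pyridine, pyridine, THF, 0 °C → rt
Reagents that add atoms: none
Why: Buffered HF desilylation frees the C9 alcohol without cleaving or migrating the acetates.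

## Compound list

1 | geraniol | CC(C)=CCC/C(C)=C/CO | starting material
2 | geranyl PMB ether | CC(C)=CCC/C(C)=C/COCc1ccc(OC)cc1 | intermediate
3 | (2E,6E)‑8‑(PMB‑oxy)‑2,6‑dimethylocta‑2,6‑dien‑1‑ol | OC/C(C)=C/CC/C(C)=C/COCc1ccc(OC)cc1 | intermediate
4 | acetate of 3 | CC(=O)OC/C(C)=C/CC/C(C)=C/COCc1ccc(OC)cc1 | intermediate
5 | (2E,6E)‑allyl pinacol boronate | CC1(C)OB(C/C(C)=C/CC/C(C)=C/COCc2ccc(OC)cc2)OC1(C)C | intermediate
6 | (tert‑butyldimethylsilyloxy)acetaldehyde | O=CCO[Si](C)(C)C(C)(C)C | starting material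
7 | pinacol borate ester of 8 | CC(C)(C)[Si](C)(C)OC[C@H](OB1OC(C)(C)C(C)(C)O1)[C@H](CC/C(C)=C/COCc1ccc(OC)cc1)C(C)=C | intermediate
8 | (2R,3R,6E)‑1‑TBSO‑8‑PMBO‑6‑methyl‑3‑isopropenyloct‑6‑en‑2‑ol | CC(C)(C)[Si](C)(C)OC[C@H](O)[C@H](CC/C(C)=C/COCc1ccc(OC)cc1)C(C)=C | intermediate
9 | (2R,3R,6E)‑8‑PMBO‑6‑methyl‑3‑isopropenyloct‑6‑ene‑1,2‑diol | OC[C@H](O)[C@H](CC/C(C)=C/COCc1ccc(OC)cc1)C(C)=C | intermediate
10 | bis‑TES ether of 9 | CC[Si](CC)(CC)OC[C@H](O[Si](CC)(CC)CC)[C@H](CC/C(C)=C/COCc1ccc(OC)cc1)C(C)=C | intermediate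
11 | (2E,6R,7R)‑3‑methyl‑6‑isopropenyl‑7,8‑bis(TESO)oct‑2‑en‑1‑ol | CC[Si](CC)(CC)OC[C@H](O[Si](CC)(CC)CC)[C@H](CC/C(C)=C/CO)C(C)=C | intermediate
12 | (2E,6R,7R)‑1‑chloro‑3‑methyl‑6‑isopropenyl‑7,8‑bis(TESO)oct‑2‑ene | CC[Si](CC)(CC)OC[C@H](O[Si](CC)(CC)CC)[C@H](CC/C(C)=C/CCl)C(C)=C | intermediate
13 | propargyl alcohol | C#CCO | starting material
14 | (Z)‑alkenylmagnesium alkoxide | C/C(CO[Mg]Br)=C/[Mg]Br | intermediate
15 | (Z)‑3‑iodo‑2‑methylprop‑2‑en‑1‑ol | OC/C(C)=C\I | intermediate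
16 | (Z)‑3‑iodo‑2‑methylprop‑2‑enal | O=C/C(C)=C\I | intermediate
17 | rac‑(1Z)‑1‑iodo‑2‑methylpenta‑1,4‑dien‑3‑ol | C=CC(O)/C(C)=C\I | intermediate
18 | (1Z,3S)‑1‑iodo‑2‑methylpenta‑1,4‑dien‑3‑ol | C=C[C@H](O)/C(C)=C\I | intermediate
19 | TBS ether of 18 | C=C[C@H](O[Si](C)(C)C(C)(C)C)/C(C)=C\I | intermediate
20 | B‑alkyl‑9‑BBN adduct of 19 | B1(CC[C@H](O[Si](C)(C)C(C)(C)C)/C(C)=C\I)C2CCCC1CCC2 | intermediate
21 | (3S,4Z)‑3‑TBSO‑5‑iodo‑4‑methylpent‑4‑en‑1‑ol | OCC[C@H](O[Si](C)(C)C(C)(C)C)/C(C)=C\I | intermediate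
22 | (1Z,3S)‑3‑TBSO‑5‑chloro‑1‑iodo‑2‑methylpent‑1‑ene | ClCC[C@H](O[Si](C)(C)C(C)(C)C)/C(C)=C\I | intermediate
23 | (Z)‑alkenyllithium from 22 | ClCC[C@H](O[Si](C)(C)C(C)(C)C)/C(C)=C\[Li] | intermediate
24 | (Z)‑alkenylzinc bromide from 23 | ClCC[C@H](O[Si](C)(C)C(C)(C)C)/C(C)=C\[Zn]Br | intermediate
25 | coupled chloro‑triene (3S,4Z,7E,11R,12R) | ClCC[C@H](O[Si](C)(C)C(C)(C)C)/C(C)=C\C/C=C(C)/CC[C@H](C(C)=C)[C@H](CO[Si](CC)(CC)CC)O[Si](CC)(CC)CC | intermediate
26 | iodide corresponding to 25 | ICC[C@H](O[Si](C)(C)C(C)(C)C)/C(C)=C\C/C=C(C)/CC[C@H](C(C)=C)[C@H](CO[Si](CC)(CC)CC)O[Si](CC)(CC)CC | intermediate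
27 | triethyl phosphonoacetate | CCOC(=O)CP(=O)(OCC)OCC | starting material
28 | α‑alkylated phosphonoacetate (C12 epimers) | CCOC(=O)C(CC[C@H](O[Si](C)(C)C(C)(C)C)/C(C)=C\C/C=C(C)/CC[C@H](C(C)=C)[C@H](CO[Si](CC)(CC)CC)O[Si](CC)(CC)CC)P(=O)(OCC)OCC | intermediate
29 | alkoxydimethylsulfonium chloride from 28 | CCOC(=O)C(CC[C@H](O[Si](C)(C)C(C)(C)C)/C(C)=C\C/C=C(C)/CC[C@H](C(C)=C)[C@H](CO[S+](C)C)O[Si](CC)(CC)CC)P(=O)(OCC)OCC.[Cl-] | intermediate
30 | aldehyde phosphonate | CCOC(=O)C(CC[C@H](O[Si](C)(C)C(C)(C)C)/C(C)=C\C/C=C(C)/CC[C@H](C(C)=C)[C@H](C=O)O[Si](CC)(CC)CC)P(=O)(OCC)OCC | intermediate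
31 | macrocyclic ethyl ester (9‑OTBS, 14‑OTES) | C=C(C)[C@H]1CC/C(C)=C/C/C=C(/C)[C@@H](O[Si](C)(C)C(C)(C)C)CC/C(C(=O)OCC)=C\[C@@H]1O[Si](CC)(CC)CC | intermediate
32 | macrocyclic C18 alcohol (9‑OTBS, 14‑OTES) | C=C(C)[C@H]1CC/C(C)=C/C/C=C(/C)[C@@H](O[Si](C)(C)C(C)(C)C)CC/C(CO)=C\[C@@H]1O[Si](CC)(CC)CC | intermediate
33 | macrocyclic 14,18‑diol 9‑TBS ether | C=C(C)[C@H]1CC/C(C)=C/C/C=C(/C)[C@@H](O[Si](C)(C)C(C)(C)C)CC/C(CO)=C\[C@@H]1O | intermediate
34 | 14,18‑diacetate 9‑TBS ether | C=C(C)[C@H]1CC/C(C)=C/C/C=C(/C)[C@@H](O[Si](C)(C)C(C)(C)C)CC/C(COC(C)=O)=C\[C@@H]1OC(C)=O | intermediate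
35 | CNP0097266.2 | C=C(C)[C@H]1CC/C(C)=C/C/C=C(/C)[C@@H](O)CC/C(COC(C)=O)=C\[C@@H]1OC(C)=O | target

## Step count and risks

Total: 25 steps. Longest linear sequence: 18 steps (steps 1–9, then 17–25, from geraniol). The southern branch is 7 steps (10–16).

Most likely to fail:

Step 5 (enantioselectivity of the catalysed allylboration with an α‑silyloxy aldehyde and a trisubstituted allylboronate). The fallback sets out from 3 and comes back at 9. Alcohol 3 is converted with CBr4/PPh3 into the allylic bromide F1. A chromium‑catalysed asymmetric Nozaki–Hiyama allylation of 6 (CrCl2 10 mol %, chiral bis(oxazolinyl)carbazole ligand, Mn, TMSCl, i‑Pr2NEt, THF, 0 °C) then gives the anti adduct as its trimethylsilyl ether F2, with the anti relationship coming from the allylchromium chair transition state and the face from the ligand. TBAF removes both silyl groups to give 9.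

Step 17 (vinyllithium generation beside an alkyl chloride and the alkenyl–allyl coupling). The fallback sets out from 22 and comes back at 25. Palladium‑catalysed stannylation of 22 (Me3SnSnMe3, Pd(PPh3)4, toluene, 80 °C) gives the (Z)‑alkenylstannane F3 without any organolithium. A neutral Stille coupling of it with 12 (Pd2(dba)3, AsPh3, NMP/THF, 40 °C) gives 25.

Step 21 (yield and E/Z ratio of the macrocyclic olefination). The fallback sets out from 22 and 12 and comes back at 31; it makes C12=C13 intermolecularly and closes the ring at C6–C7 instead. NaI in 2‑butanone converts 22 into the diiodide F4 (only the alkyl chloride exchanges). Alkylation of 27 (NaH, DMF) gives the vinyl iodide phosphonate F5, and Me3SnSnMe3/Pd(PPh3)4 gives the alkenylstannane phosphonate F6. Selective Swern oxidation of 12 gives the α‑silyloxy aldehyde F7 with the allylic chloride intact. Intermolecular Horner–Wadsworth–Emmons reaction of F6 with F7 (LiCl, i‑Pr2NEt, MeCN) gives the acyclic (E)‑enoate F8. An intramolecular Stille alkenyl–allyl coupling (Pd2(dba)3, AsPh3, THF/NMP, high dilution) then closes the 14‑membered ring to 31.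

## Further compounds

F1 | step 5 | 1‑({[(2E,6E)‑8‑bromo‑3,7‑dimethylocta‑2,6‑dien‑1‑yl]oxy}methyl)‑4‑methoxybenzene | BrC/C(C)=C/CC/C(C)=C/COCc1ccc(OC)cc1
F2 | step 5 | trimethylsilyl ether of 8 | CC(C)(C)[Si](C)(C)OC[C@H](O[Si](C)(C)C)[C@H](CC/C(C)=C/COCc1ccc(OC)cc1)C(C)=C
F3 | step 17 | (1Z,3S)‑3‑TBSO‑5‑chloro‑2‑methyl‑1‑(trimethylstannyl)pent‑1‑ene | ClCC[C@H](O[Si](C)(C)C(C)(C)C)/C(C)=C\[Sn](C)(C)C
F4 | step 21 | (1Z,3S)‑3‑TBSO‑1,5‑diiodo‑2‑methylpent‑1‑ene | ICC[C@H](O[Si](C)(C)C(C)(C)C)/C(C)=C\I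
F5 | step 21 | ethyl (5S,6Z)‑5‑TBSO‑2‑(diethoxyphosphoryl)‑7‑iodo‑6‑methylhept‑6‑enoate | CCOC(=O)C(CC[C@H](O[Si](C)(C)C(C)(C)C)/C(C)=C\I)P(=O)(OCC)OCC
F6 | step 21 | ethyl (5S,6Z)‑5‑TBSO‑2‑(diethoxyphosphoryl)‑6‑methyl‑7‑(trimethylstannyl)hept‑6‑enoate | CCOC(=O)C(CC[C@H](O[Si](C)(C)C(C)(C)C)/C(C)=C\[Sn](C)(C)C)P(=O)(OCC)OCC
F7 | step 21 | (2R,3R,6E)‑8‑chloro‑6‑methyl‑3‑(prop‑1‑en‑2‑yl)‑2‑(triethylsilyloxy)oct‑6‑enal | O=C[C@H](O[Si](CC)(CC)CC)[C@H](CC/C(C)=C/CCl)C(C)=C
F8 | step 21 | acyclic (E)‑enoate bearing the alkenylstannane and the allylic chloride | CCOC(=O)/C(CC[C@H](O[Si](C)(C)C(C)(C)C)/C(C)=C\[Sn](C)(C)C)=C/[C@H](O[Si](CC)(CC)CC)[C@H](CC/C(C)=C/CCl)C(C)=C
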